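## Structural features

- Compound 42 is a briarane-type diterpenoid. Its cyclohexene ring A (C1, C10–C14) is trans-fused through C1–C10 to a ten-membered carbocycle (C1–C10), and a γ-lactone (C7–O–C19(=O)–C17–C8) is fused across C7–C8. Methyl groups sit on C1, C5, C11 and C17.
- Ten stereocentres lie in two contiguous runs, C7–C8(–C17)–C9–C10(–C11–C12)–C1–C2–C3. Only C4–C6, with the (Z)-C5=C6 alkene, interrupt them.
- Three carbinol carbons are fully substituted (C8, C11, C17), two of them adjacent, and C1 is an all-carbon quaternary centre next to the C2 carbinol. C2–O/C3–O are syn along the chain. The C11 and C12 hydroxyls are cis to each other and trans to C9 and the C1 methyl.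
- Fragile points: the C3 acetate beside the free C2 hydroxyl (acyl migration), the allylic lactone C7–O bond, the β-hydroxy lactone C8–C17 (retro-aldol once C8–O is an alkoxide) and the tertiary allylic-type alcohols of ring A.
- The real difficulty is the ten-membered ring with its Z trisubstituted alkene, flanked by the dense C7/C8/C17/C9 oxygen array.
- The key step uses the segment C3(OH)–C4H2–C5(CH3)=C6–C7(O). This is the retron of a vinylogous aldol between a C3 aldehyde and the γ-carbon of a 3-methylbut-2-enoyl ketone at C7. Because C8 is fully substituted, that ketone can be enolised only through its γ-methyl groups.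

## Logic of the disconnections

**42 back to 38.** Only C–O bonds are cut: the C11/C12 acetal, the C2 benzyl-type ether and the C9 acetate. Silyl ethers on O8/O9, a PMB ether on O2 and an acetonide on O11/O12 form an orthogonal set, so C9 can be acetylated (39 to 40) while C2 and C12 stay masked. The demand is that the last two deprotections (40 to 41 to 42) are neutral or weakly acidic so the C3 acetate does not migrate.

**38 back to 36.** The lactone O7–C19 bond and the C7–H bond are cut. This returns C7 to the ketone needed for ring closure and C19 to an activated dioxolanone carbonyl. The forward step must deliver hydride to one face of C7 and let the new hydroxyl acylate itself.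

**36 and 35 back to 33.** The C3–C4 bond is cut (the strategic step); the acetate is removed first. This opens the ten-membered ring to an open-chain keto aldehyde in which every other stereocentre is already present. The forward step needs γ- over α-attack, ring closure over oligomerisation, a Z alkene and one face of the aldehyde.

**33 back to 31 and 29.** No skeletal bond is cut. The C3 aldehyde is traced to a vinyl group and the C7 enone to a tertiary propargylic alcohol, because neither an aldehyde nor an enone would survive the enolate and acetylide steps before them. The forward steps need an oxidative cleavage that spares two other alkenes and a clean 1,3-oxygen shift.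

**29 back to 23 and 26.** The C8–C17 bond is cut. This splits off C17–C19 with its methyl and oxygen as a lactic acid unit and leaves a ketone at C8. The forward aldol must control the enolate face (through the acetal of 26) and the ketone face (through the C9 silyl ether of 23).

**23 back to 19 and 20.** The C7–C8 bond is cut. C5–C7 then come from a commercial alkyne, and C8 is an aldehyde carrying the C9 stereocentre. The only demand is addition without loss of the α-silyloxy centre.

**19 and 18 back to 16, 15 and 13.** The C11–O and C12–O bonds are cut back to a ring A diene, which is traced through its triflate to an enone. This removes two stereocentres in one syn-dihydroxylation. The forward step must choose the correct alkene and the correct face.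

**13 back to 12, 11, 10, 9 and 8.** The C2–C3 bond (vinyl addition) and the C2–H bond (ketone reduction) are cut, leaving a C2 aldehyde on quaternary C1. The reduction must set C2 against a fully substituted neighbour.

**8 back to 5 and 7.** The C10–C11 and C1–C14 bonds are cut (Diels–Alder). Ring A, quaternary C1 and C10 fall to an acyclic enal and a siloxy diene. The forward step needs para regiochemistry and one dienophile face, both governed by the C9 stereocentre.

**5 back to 4, 3, 1 and 2; 7 back to 6; 26 back to 24 and 25.** The C1=C10 alkene is cut (Wittig). C9 is traced to a chiral-pool glyceraldehyde, the diene to an ethyl ketone and the dioxolanone to (R)-lactic acid. The demands are E geometry and a cis acetal.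

## Other disconnections considered

**Alternative 1:** The cut is C9–C10 (with C11–CH3) on a preformed six-membered ring.
- Forward key step: under Cu(OTf)2/phosphoramidite catalysis a vinyl group is transferred from zinc to one enantiotopic alkene of the symmetric dienone A1, and the zinc enolate is methylated to give A2.
- In favour: A2 carries C1, C10 and C11 after one catalytic operation on a very cheap dienone, and its C1/C10 configuration matches 42. This is shorter than steps 1–5 of the chosen plan and uses a catalyst rather than the chiral pool; on both counts it is the better entry to ring A.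
- Against: no ring is closed and the ten-membered ring is untouched. C9 arrives as a terminal alkene carbon, so its carbinol centre must be created later beside two quaternary neighbours, whereas the chosen plan takes C9 from compound 1. The addition must also occur anti to the dichloromethyl group, the CHCl2 group must be unmasked to the C2 aldehyde, and C11 still needs its hydroxyl.
- Comparison: mechanistically it is as reliable as the Diels–Alder step of the chosen plan. It would be a different way to a ring A block, not a substitute for the macrocyclisation; the later work (C2/C3, C11/C12 diol, C8/C17) is the same or longer.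

**Alternative 2:** The cut is C1–C10 together with the C11–O bond.
- Forward key step: a boron Lewis acid (BF3·OEt2) opens the C1–C2 epoxide of the fourteen-membered ring A3 at tertiary allylic C1, the C10=C11 alkene attacks through C10, and water traps the C11 cation to give A4.
- In favour: ring A and the ten-membered ring form together with C1, C10 and C11 in one operation, and A4 is one desilylation from 42. In convergence and in steps after the macrocycle it is clearly better than the chosen plan.
- Against: the whole problem moves to making A3, a fourteen-membered ring that already carries seven stereocentres, the lactone, an (E)-trisubstituted alkene and a trisubstituted epoxide. The cationic cascade has many exits: proton loss from the C11 cation, allylic transposition through C13=C14, semipinacol-type opening of the epoxide, and ionisation of the allylic lactone or tertiary alcohols. The faces at C1, C10 and C11 would be set only by an unknown macrocycle conformation.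
- Comparison: the chosen plan fixes C1 and C10 by a cycloaddition with understood control and asks its ring closure for one bond and one stereocentre; it is longer but more predictable.

**Alternative 3:** The cut is C7–C8 and C9–O.
- Forward key step: hypochlorite oxidation of the (Z)-enal oxime A5 triggers an intramolecular nitrile oxide cycloaddition onto the C10 vinyl group, giving the isoxazoline-bridged ten-membered ring A6.
- In favour: this is an established, neutral ring closure with no strong base, the Z alkene is in place beforehand, and the isoxazoline is a masked C7 ketone/C9 carbinol. In precedent for the ring-closing event it is better than the chosen key step.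
- Against: C8 is delivered as a CH2 group. After N–O cleavage a C8–C17 bond and a C8–O bond would both have to be made at the α-carbon of a β-hydroxy ketone inside the ring, where retro-aldol and dehydration compete, and C17–C19 are still missing. The bridged closure must beat nitrile oxide dimerisation, and the C9 face rests on ring conformation.
- Comparison: the chosen plan closes the ring with C8, C17 and C19 complete, so less work follows the ring closure; the price is a ring closure without direct precedent.

Key step: step 22

**Remarks on the chemistry and design choices:**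
- The lactate unit is carried as the cis-2-tert-butyl dioxolanone. An acetone-derived dioxolanone would lose the stereocentre on enolisation.
- O8 and O9 carry two triethylsilyl ethers in place of a five-membered silylene, which is hydrolytically labile and would cost extra steps.
- An aluminium-bound α-alkoxy aldehyde reacting by the open-chain dipolar model would give the 2,3-anti alcohol, whereas 42 is 2,3-syn. The C3 configuration therefore has to come from the ring closure itself and is backed by the fallback.
- C5–C6 is a single bond in the dienolate, so either C5 methyl may be deprotonated.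
- Assumption: compounds 1, 2, 6, 20, 24 and 25 are commercial. C11 in compounds 8–13 is an inconsequential mixture.

## Route

Step 1
Reactants: 1 (R)-2,2-dimethyl-1,3-dioxolane-4-carbaldehyde; 2 2-(triphenylphosphoranylidene)propanal
Product: 3 (E)-3-[(4S)-2,2-dimethyl-1,3-dioxolan-4-yl]-2-methylprop-2-enal
Conditions: toluene, 80 °C
Reagents that add atoms: none
Why: Wittig olefination with a formyl-stabilised ylide, which should give the (E)-enal (C9 cis to the future C1 methyl); the C9 stereocentre comes unchanged from the mannitol-derived aldehyde.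

Step 2
Reactants: 3 (E)-3-[(4S)-2,2-dimethyl-1,3-dioxolan-4-yl]-2-methylprop-2-enal
Product: 4 (4S,E)-4,5-dihydroxy-2-methylpent-2-enal
Conditions: AcOH/H2O (4:1), 40 °C
Reagents that add atoms: none
Why: Acid hydrolysis of a terminal isopropylidene acetal, done here so that no second acetal has to be distinguished later; the E geometry keeps the hydroxyls away from the formyl group, so no lactol can form.

Step 3
Reactants: 4 (4S,E)-4,5-dihydroxy-2-methylpent-2-enal
Product: 5 (4S,E)-2-methyl-4,5-bis(triethylsilyloxy)pent-2-enal
Conditions: Et3SiCl, imidazole, DMF, 0 °C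
Reagents that add atoms: chlorotriethylsilane CC[Si](Cl)(CC)CC
Why: Standard silylation of both hydroxyls; the primary silyl ether is the later handle for C8 and the secondary one is the non-chelating C9 group used for stereocontrol in steps 5 and 19.

Step 4
Reactants: 6 pent-1-en-3-one
Product: 7 (Z)-3-(triisopropylsilyloxy)penta-1,3-diene
Conditions: iPr3SiOTf, Et3N, Et2O, 0 °C
Reagents that add atoms: triisopropylsilyl trifluoromethanesulfonate CC(C)[Si](C(C)C)(C(C)C)OS(=O)(=O)C(F)(F)F
Why: Soft enolisation of the ethyl ketone gives the (Z)-silyl enol ether, that is, the 2-siloxy diene with the methyl group on the outside of the cisoid diene.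

Step 5
Reactants: 5 (4S,E)-2-methyl-4,5-bis(triethylsilyloxy)pent-2-enal; 7 (Z)-3-(triisopropylsilyloxy)penta-1,3-diene
Product: 8 ring A aldehyde, 6-[(1S)-1,2-bis(triethylsilyloxy)ethyl]-1,5-dimethyl-4-(triisopropylsilyloxy)cyclohex-3-ene-1-carbaldehyde (ring positions 1 and 6 = C1 and C10, configured as in 42; position 5 = C11 as a mixture)
Conditions: Me2AlCl (0.5 equiv), CH2Cl2, −78 → −40 °C
Reagents that add atoms: none
Why: Lewis acid-promoted Diels–Alder reaction in which the methyl-bearing enol ether terminus bonds to the β-carbon C10, so the siloxy carbon C12 ends para to C1, and the E dienophile places C2 and C9 trans. A(1,3) strain with the C1 methyl holds the C9–H in the alkene plane and the diene adds anti to the C9–O bond, which sets C1 and C10 as in 42; C11 is erased in step 11.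

Step 6
Reactants: 8 ring A aldehyde
Product: 9 C2 allylic alcohols (both C2 epimers), 1-(ring A)-prop-2-en-1-ol
Conditions: CH2=CHMgBr, THF, −78 °C
Reagents that add atoms: vinylmagnesium bromide C=C[Mg]Br
Why: Grignard addition to a non-enolisable neopentyl aldehyde; Felkin–Anh attack anti to C10 would favour the 2-epimer, which is irrelevant because C2 is reset in step 8.

Step 7
Reactants: 9 C2 allylic alcohols
Product: 10 C2 vinyl ketone, 1-(ring A)-prop-2-en-1-one
Conditions: Dess–Martin periodinane, NaHCO3, CH2Cl2, 0 °C
Reagents that add atoms: none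
Why: Dess–Martin oxidation under buffered conditions that leave the silyl enol ether and the silyl ethers intact; both epimers of 9 converge.

Step 8
Reactants: 10 C2 vinyl ketone
Product: 11 C2 allylic alcohol configured at C2 as in 42
Conditions: (S)-2-methyl-CBS-oxazaborolidine (0.2 equiv), BH3·SMe2, THF, −40 °C; MeOH
Reagents that add atoms: none
Why: Corey–Bakshi–Shibata 1,2-reduction with the fully substituted C1 as the large and the vinyl as the small ketone substituent, for which the (S)-catalyst delivers hydride to the face giving the C2 configuration of 42. Felkin–Anh attack of hydride anti to C10 points the same way, so reagent and substrate are matched.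

Step 9
Reactants: 11 C2 allylic alcohol
Product: 12 C2 4-methoxybenzyl (PMB) ether
Conditions: NaH, 4-MeOC6H4CH2Cl, Bu4NI (cat.), THF/DMF, 0 °C → rt
Reagents that add atoms: 4-methoxybenzyl chloride COc1ccc(CCl)cc1
Why: Williamson etherification; basic conditions are chosen because an acid-activated benzyl donor could alkylate the silyl enol ether, and silyl migration to the trans-disposed, remote C2 alkoxide is not expected.

Step 10
Reactants: 12 C2 PMB ether
Product: 13 ring A enone (C12 ketone, C13=C14), C2 PMB ether
Conditions: Pd(OAc)2 (1.1 equiv), MeCN, rt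
Reagents that add atoms: none
Why: Saegusa–Ito oxidation: the regiodefined silyl enol ether gives a palladium enolate at C13 and β-hydride elimination can only take a C14 hydrogen because C1 is quaternary.

Step 11
Reactants: 13 ring A enone
Product: 15 C12 dienyl triflate (C11=C12(OTf)–C13=C14), via potassium dienolate 14 (not isolated)
Conditions: KN(SiMe3)2, THF, −78 °C; PhNTf2, −78 → 0 °C
Reagents that add atoms: N-phenylbis(trifluoromethanesulfonimide) O=S(=O)(N(c1ccccc1)S(=O)(=O)C(F)(F)F)C(F)(F)F
Why: The only acidic proton is C11–H (C1 is quaternary, so there is no γ-proton), and O-sulfonylation of the cross-conjugated enolate is standard; the C11 stereocentre is erased.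

Step 12
Reactants: 15 C12 dienyl triflate
Product: 16 ring A 1,3-diene (C11(CH3)=C12–C13=C14)
Conditions: Pd(OAc)2 (5 mol %), PPh3, Bu3N, HCO2H, DMF, 60 °C
Reagents that add atoms: none
Why: Palladium-catalysed formate reduction of an enol triflate (oxidative addition to zerovalent palladium, formate-to-hydride exchange with loss of CO2, reductive elimination); the quaternary C1 rules out aromatisation.

Step 13
Reactants: 16 ring A 1,3-diene
Product: 17 C11,C12-cis-diol configured as in 42
Conditions: OsO4 (2 mol %), NMO (1.05 equiv), acetone/H2O, 0 °C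
Reagents that add atoms: osmium tetroxide O=[Os](=O)(=O)=O; N-methylmorpholine N-oxide C[N+]1([O-])CCOCC1
Why: Catalytic syn-dihydroxylation of the trisubstituted terminus of the conjugated diene, the most electron-rich alkene, ahead of C13=C14 and of the vinyl group, which is deactivated by its allylic ether. The face syn to C9 and the C1 methyl is screened in either half-chair by an axial group, so both oxygens should enter anti to them, cis to each other as in 42.

Step 14
Reactants: 17 C11,C12-cis-diol
Product: 18 C11,C12-acetonide
Conditions: 2-methoxypropene, PPTS (cat.), CH2Cl2, 0 °C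
Reagents that add atoms: 2-methoxypropene C=C(C)OC
Why: Acetal formation on a cis-1,2-diol under aprotic, weakly acidic conditions that the silyl ethers tolerate.

Step 15
Reactants: 18 C11,C12-acetonide
Product: 19 C8 aldehyde with C9 triethylsilyl ether
Conditions: (COCl)2, DMSO, CH2Cl2, −78 → −30 °C; Et3N
Reagents that add atoms: none
Why: Swern conditions cleave and oxidise a primary triethylsilyl ether directly while the hindered secondary one stays, which saves a separate deprotection; the α-silyloxy aldehyde is used at once.

Step 16
Reactants: 19 C8 aldehyde; 20 2-methyl-2-(trimethylsilyloxy)but-3-yne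
Product: 22 C8 propargylic alcohols (both C8 epimers) carrying C5–OSiMe3, via lithium acetylide 21 (not isolated)
Conditions: n-BuLi, THF, −78 °C (20); then 19, −78 °C; NH4Cl
Reagents that add atoms: none
Why: Acetylide addition to an aldehyde forms C7–C8 and brings in C5–C7 with the tertiary oxygen needed for the later 1,3-shift; the C8 configuration is irrelevant because it is oxidised next.

Step 17
Reactants: 22 C8 propargylic alcohols
Product: 23 C8 ynone
Conditions: Dess–Martin periodinane, NaHCO3, CH2Cl2, 0 °C
Reagents that add atoms: none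
Why: Dess–Martin oxidation of a propargylic alcohol under buffered conditions that should not epimerise the α-silyloxy centre C9.

Step 18
Reactants: 24 (R)-lactic acid; 25 pivalaldehyde
Product: 26 (2R,5R)-2-tert-butyl-5-methyl-1,3-dioxolan-4-one
Conditions: TsOH·H2O (cat.), H2SO4 (cat.), pentane, reflux, water separator; crystallisation
Reagents that add atoms: none
Why: Acid-catalysed acetalisation of an α-hydroxy acid, which gives mainly the cis acetal; the new acetal centre stores the lactate configuration for step 19.

Step 19
Reactants: 23 C8 ynone; 26 (2R,5R)-2-tert-butyl-5-methyl-1,3-dioxolan-4-one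
Product: 29 aldol adduct as C8 triethylsilyl ether (C8 and C17 as in 42), via lithium enolate 27 (not isolated), via lithium aldolate 28 (not isolated)
Conditions: LiN(iPr)2, THF, −78 °C (26, 1.5 equiv); 23, −78 °C; Et3SiOTf, −78 → −40 °C
Reagents that add atoms: triethylsilyl trifluoromethanesulfonate CC[Si](CC)(CC)OS(=O)(=O)C(F)(F)F
Why: Aldol addition of a 2-tert-butyl-dioxolanone enolate (self-regeneration of the lactate stereocentre): C8 enters trans to the tert-butyl group, which fixes C17 with overall retention. The ketone face follows the polar Felkin–Anh model for an α-silyloxy ketone (C9–O anti to the incoming enolate), which gives the C8 configuration of 42. Conjugate addition is blocked by the fully substituted C5, and silylation of the aldolate in the flask prevents retro-aldol and a later oxa-Michael closure.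

Step 20
Reactants: 29 aldol adduct as C8 triethylsilyl ether
Product: 31 C7 3-methylbut-2-enoyl ketone still carrying the C2 vinyl group, via tertiary carbinol 30 (not isolated)
Conditions: PPTS (cat.), MeOH, 0 °C; then Ph3PAuNTf2 (5 mol %), MeOH (2 equiv), toluene, rt
Reagents that add atoms: none
Why: Methanolysis removes only the unhindered tertiary trimethylsilyl ether. The gold-catalysed Meyer–Schuster rearrangement (alkyne activation, attack of methanol at C7, loss of the C5 hydroxyl, hydrolysis) then moves the oxygen from C5 to C7; ionisation at C8 is excluded by its silyl ether and electron-poor neighbours.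

Step 21
Reactants: 31 C7 3-methylbut-2-enoyl ketone with C2 vinyl group
Product: 33 seco keto aldehyde (C3 aldehyde, C2 PMB ether, C7 3-methylbut-2-enoyl ketone, O8 and O9 as triethylsilyl ethers, C17/C19 as tert-butyl dioxolanone), via vicinal diol 32 (not isolated)
Conditions: OsO4 (2 mol %), NaIO4, 2,6-lutidine, dioxane/H2O (3:1), 0 °C → rt
Reagents that add atoms: osmium tetroxide O=[Os](=O)(=O)=O; sodium periodate [Na+].[O-]I(=O)(=O)=O
Why: Lemieux–Johnson cleavage: the monosubstituted vinyl group is osmylated faster than the hindered, doubly allylic-oxygenated C13=C14 alkene and the electron-poor enone, and periodate cleaves diol 32 to the C3 aldehyde without touching C2.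

Step 22
Reactants: 33 seco keto aldehyde
Product: 35 ten-membered C3-hydroxy C7-enone with (Z)-C5=C6, via aluminium dienolate 34 (not isolated)
Conditions: Al(OC6H3-2,6-Ph2)3 (3.5 equiv), toluene, −78 °C; then slow addition to lithium 2,2,6,6-tetramethylpiperidide (2 equiv), THF/toluene, −78 → −40 °C, 0.003 M
Reagents that add atoms: none
Why: Proposed new method: the aldehyde, enone and dioxolanone carbonyls are first bound to the bulky aluminium tris(2,6-diphenylphenoxide), which buries the carbonyl carbons, C6 and the C2 hydrogen, so that the hindered lithium amide can only take a proton from a C5 methyl group; the aluminium dienolate 34 then adds through its terminal carbon C4 to the activated C3 aldehyde and forms C3–C4. The closest known reaction type is the intermolecular γ-selective vinylogous aldol of enones and enoates precomplexed to this aluminium phenoxide, together with its macrolactone-forming intramolecular version with ester tethers; closure of a carbocycle from a ketone dienolate is the new element. The ten-membered ring closes by exo addition of C4 to the C3 carbonyl, whose oxygen stays outside the ring. C5–C6 is a single bond in the dienolate, so only the cisoid rotamer can bring C4 within reach of C3, and a cis alkene is also the less strained one in a ten-membered ring; this gives the Z enone. The new C3 stereocentre is controlled by the conformation of the forming ring: C4 is expected to add anti to the fully substituted C1 with the aluminium-bound oxygen on the periphery, which leads to the 2,3-syn alcohol; an open-chain dipolar preference would favour 2,3-anti, so this face selectivity is the least secure element. γ- over α-attack is secured by the aluminium reagent, ring closure over oligomerisation by high dilution, absence of an α′-enolate by quaternary C8, and absence of retro-aldol by the C8 silyl ether.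

Step 23
Reactants: 35 ten-membered C3-hydroxy C7-enone
Product: 36 C3 acetate
Conditions: Ac2O, pyridine, DMAP (cat.), CH2Cl2, 0 °C
Reagents that add atoms: acetic anhydride CC(=O)OC(C)=O
Why: Acylation of the only free hydroxyl; it is done before the enone is reduced so that C3 and C7 oxygens never compete.

Step 24
Reactants: 36 C3 acetate
Product: 38 γ-lactone (C7–O–C19) with free C17 hydroxyl, via C7 allylic alcohol 37 (not isolated)
Conditions: NaBH4, CeCl3·7H2O, MeOH/CH2Cl2, −78 °C; AcOH; then DBU (0.2 equiv), CH2Cl2, rt
Reagents that add atoms: none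
Why: Luche 1,2-reduction of the enone; hydride is expected anti to the C8–O bond (polar Felkin–Anh) on the outer face of the ring, which gives the C7 configuration of 42. Base then lets the C7 hydroxyl attack the activated dioxolanone carbonyl C19 (five-membered exo acyl transfer), closing the lactone and releasing pivalaldehyde and the C17 hydroxyl.

Step 25
Reactants: 38 γ-lactone
Product: 39 C8,C9-diol
Conditions: HF·pyridine, pyridine, THF, 0 °C → rt
Reagents that add atoms: none
Why: Buffered fluoride cleaves both triethylsilyl ethers and leaves the acetate, lactone, acetonide and PMB ether.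

Step 26
Reactants: 39 C8,C9-diol
Product: 40 C3,C9-diacetate
Conditions: Ac2O, DMAP (cat.), pyridine, CH2Cl2, 0 °C → rt
Reagents that add atoms: acetic anhydride CC(=O)OC(C)=O
Why: The only free secondary hydroxyl is at C9; the tertiary C8 and C17 hydroxyls should not be acylated under these conditions, and C2 and C12 are still protected.

Step 27
Reactants: 40 C3,C9-diacetate
Product: 41 C2 alcohol with the C11,C12-acetonide in place
Conditions: DDQ, CH2Cl2/pH 7 buffer, 0 °C
Reagents that add atoms: none
Why: Oxidative PMB cleavage under neutral buffered conditions, which avoids migration of the C3 acetate; the allylic C12 oxygen is still locked in the acetonide and cannot be oxidised.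

Step 28
Reactants: 41 C2 alcohol
Product: 42 CNP0199254.3 (target)
Conditions: AcOH/H2O (4:1), 40 °C
Reagents that add atoms: none
Why: Mild aqueous acid hydrolysis of the cis-acetonide; the conditions are too weak to ionise the allylic lactone or to move the acetates.

## Compound list

1 | (R)-2,2-dimethyl-1,3-dioxolane-4-carbaldehyde | CC1(C)OC[C@@H](O1)C=O | starting material
2 | 2-(triphenylphosphoranylidene)propanal | CC(C=O)=P(c1ccccc1)(c1ccccc1)c1ccccc1 | starting material
3 | (E)-3-[(4S)-2,2-dimethyl-1,3-dioxolan-4-yl]-2-methylprop-2-enal | CC1(C)OC[C@@H](O1)/C=C(\C)C=O | intermediate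
4 | (4S,E)-4,5-dihydroxy-2-methylpent-2-enal | OC[C@@H](O)/C=C(\C)C=O | intermediate
5 | (4S,E)-2-methyl-4,5-bis(triethylsilyloxy)pent-2-enal | CC[Si](CC)(CC)OC[C@@H](O[Si](CC)(CC)CC)/C=C(\C)C=O | intermediate
6 | pent-1-en-3-one | CCC(=O)C=C | starting material
7 | (Z)-3-(triisopropylsilyloxy)penta-1,3-diene | C/C=C(\O[Si](C(C)C)(C(C)C)C(C)C)C=C | intermediate
8 | ring A aldehyde (C1, C10 as in 42; C12 silyl enol ether; C9, C8 bis-silyl ether; C11 mixture) | O=C[C@@]1(C)CC=C(O[Si](C(C)C)(C(C)C)C(C)C)C(C)[C@@H]1[C@H](O[Si](CC)(CC)CC)CO[Si](CC)(CC)CC | intermediate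
9 | C2 allylic alcohols (C2 epimers) | C=CC(O)[C@@]1(C)CC=C(O[Si](C(C)C)(C(C)C)C(C)C)C(C)[C@@H]1[C@H](O[Si](CC)(CC)CC)CO[Si](CC)(CC)CC | intermediate
10 | C2 vinyl ketone | C=CC(=O)[C@@]1(C)CC=C(O[Si](C(C)C)(C(C)C)C(C)C)C(C)[C@@H]1[C@H](O[Si](CC)(CC)CC)CO[Si](CC)(CC)CC | intermediate
11 | C2 allylic alcohol, C2 as in 42 | C=C[C@@H](O)[C@@]1(C)CC=C(O[Si](C(C)C)(C(C)C)C(C)C)C(C)[C@@H]1[C@H](O[Si](CC)(CC)CC)CO[Si](CC)(CC)CC | intermediate
12 | C2 PMB ether | C=C[C@@H](OCc1ccc(OC)cc1)[C@@]2(C)CC=C(O[Si](C(C)C)(C(C)C)C(C)C)C(C)[C@@H]2[C@H](O[Si](CC)(CC)CC)CO[Si](CC)(CC)CC | intermediate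
13 | ring A enone (C12 ketone, C13=C14) | C=C[C@@H](OCc1ccc(OC)cc1)[C@@]2(C)C=CC(=O)C(C)[C@@H]2[C@H](O[Si](CC)(CC)CC)CO[Si](CC)(CC)CC | intermediate
14 | potassium C11,C12-dienolate of 13 | C=C[C@@H](OCc1ccc(OC)cc1)[C@@]2(C)C=CC([O-])=C(C)[C@@H]2[C@H](O[Si](CC)(CC)CC)CO[Si](CC)(CC)CC.[K+] | intermediate
15 | C12 dienyl triflate | C=C[C@@H](OCc1ccc(OC)cc1)[C@@]2(C)C=CC(OS(=O)(=O)C(F)(F)F)=C(C)[C@@H]2[C@H](O[Si](CC)(CC)CC)CO[Si](CC)(CC)CC | intermediate
16 | ring A 1,3-diene | C=C[C@@H](OCc1ccc(OC)cc1)[C@@]2(C)C=CC=C(C)[C@@H]2[C@H](O[Si](CC)(CC)CC)CO[Si](CC)(CC)CC | intermediate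
17 | C11,C12-cis-diol | C=C[C@@H](OCc1ccc(OC)cc1)[C@@]2(C)C=C[C@@H](O)[C@@](C)(O)[C@@H]2[C@H](O[Si](CC)(CC)CC)CO[Si](CC)(CC)CC | intermediate
18 | C11,C12-acetonide | C=C[C@@H](OCc1ccc(OC)cc1)[C@@]2(C)C=C[C@H]3OC(C)(C)O[C@@]3(C)[C@@H]2[C@H](O[Si](CC)(CC)CC)CO[Si](CC)(CC)CC | intermediate
19 | C8 aldehyde, C9 triethylsilyl ether | C=C[C@@H](OCc1ccc(OC)cc1)[C@@]2(C)C=C[C@H]3OC(C)(C)O[C@@]3(C)[C@@H]2[C@H](O[Si](CC)(CC)CC)C=O | intermediate
20 | 2-methyl-2-(trimethylsilyloxy)but-3-yne | C#CC(C)(C)O[Si](C)(C)C | starting material
21 | lithium acetylide of 20 | [Li]C#CC(C)(C)O[Si](C)(C)C | intermediate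
22 | C8 propargylic alcohols (C8 epimers) | C=C[C@@H](OCc1ccc(OC)cc1)[C@@]2(C)C=C[C@H]3OC(C)(C)O[C@@]3(C)[C@@H]2[C@H](O[Si](CC)(CC)CC)C(O)C#CC(C)(C)O[Si](C)(C)C | intermediate
23 | C8 ynone | C=C[C@@H](OCc1ccc(OC)cc1)[C@@]2(C)C=C[C@H]3OC(C)(C)O[C@@]3(C)[C@@H]2[C@H](O[Si](CC)(CC)CC)C(=O)C#CC(C)(C)O[Si](C)(C)C | intermediate
24 | (R)-lactic acid | C[C@@H](O)C(=O)O | starting material
25 | pivalaldehyde | CC(C)(C)C=O | starting material
26 | (2R,5R)-2-tert-butyl-5-methyl-1,3-dioxolan-4-one | C[C@H]1O[C@@H](C(C)(C)C)OC1=O | intermediate
27 | lithium enolate of 26 | CC1=C(O[Li])O[C@H](C(C)(C)C)O1 | intermediate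
28 | lithium C8 aldolate | C=C[C@@H](OCc1ccc(OC)cc1)[C@@]2(C)C=C[C@H]3OC(C)(C)O[C@@]3(C)[C@@H]2[C@H](O[Si](CC)(CC)CC)[C@@]([O-])(C#CC(C)(C)O[Si](C)(C)C)[C@]4(C)O[C@@H](C(C)(C)C)OC4=O.[Li+] | intermediate
29 | aldol adduct, C8 triethylsilyl ether, C5 trimethylsilyl ether | C=C[C@@H](OCc1ccc(OC)cc1)[C@@]2(C)C=C[C@H]3OC(C)(C)O[C@@]3(C)[C@@H]2[C@H](O[Si](CC)(CC)CC)[C@@](O[Si](CC)(CC)CC)(C#CC(C)(C)O[Si](C)(C)C)[C@]4(C)O[C@@H](C(C)(C)C)OC4=O | intermediate
30 | C5 tertiary carbinol | C=C[C@@H](OCc1ccc(OC)cc1)[C@@]2(C)C=C[C@H]3OC(C)(C)O[C@@]3(C)[C@@H]2[C@H](O[Si](CC)(CC)CC)[C@@](O[Si](CC)(CC)CC)(C#CC(C)(C)O)[C@]4(C)O[C@@H](C(C)(C)C)OC4=O | intermediate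
31 | C7 3-methylbut-2-enoyl ketone with C2 vinyl group | C=C[C@@H](OCc1ccc(OC)cc1)[C@@]2(C)C=C[C@H]3OC(C)(C)O[C@@]3(C)[C@@H]2[C@H](O[Si](CC)(CC)CC)[C@@](O[Si](CC)(CC)CC)(C(=O)C=C(C)C)[C@]4(C)O[C@@H](C(C)(C)C)OC4=O | intermediate
32 | vicinal diol from the vinyl group (C3 carbinol mixture) | OCC(O)[C@@H](OCc1ccc(OC)cc1)[C@@]2(C)C=C[C@H]3OC(C)(C)O[C@@]3(C)[C@@H]2[C@H](O[Si](CC)(CC)CC)[C@@](O[Si](CC)(CC)CC)(C(=O)C=C(C)C)[C@]4(C)O[C@@H](C(C)(C)C)OC4=O | intermediate
33 | seco keto aldehyde (key-step precursor) | O=C[C@@H](OCc1ccc(OC)cc1)[C@@]2(C)C=C[C@H]3OC(C)(C)O[C@@]3(C)[C@@H]2[C@H](O[Si](CC)(CC)CC)[C@@](O[Si](CC)(CC)CC)(C(=O)C=C(C)C)[C@]4(C)O[C@@H](C(C)(C)C)OC4=O | intermediate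
34 | C4,C7-dienolate, aluminium-bound (written as lithium salt) | O=C[C@@H](OCc1ccc(OC)cc1)[C@@]2(C)C=C[C@H]3OC(C)(C)O[C@@]3(C)[C@@H]2[C@H](O[Si](CC)(CC)CC)[C@@](O[Si](CC)(CC)CC)(C([O-])=CC(C)=C)[C@]4(C)O[C@@H](C(C)(C)C)OC4=O.[Li+] | intermediate
35 | ten-membered C3-hydroxy C7-enone (key-step product) | O[C@H]1C/C(C)=C\C(=O)[C@@](O[Si](CC)(CC)CC)([C@]5(C)O[C@@H](C(C)(C)C)OC5=O)[C@@H](O[Si](CC)(CC)CC)[C@H]2[C@]3(C)OC(C)(C)O[C@@H]3C=C[C@]2(C)[C@@H]1OCc4ccc(OC)cc4 | intermediate
36 | C3 acetate | CC(=O)O[C@H]1C/C(C)=C\C(=O)[C@@](O[Si](CC)(CC)CC)([C@]5(C)O[C@@H](C(C)(C)C)OC5=O)[C@@H](O[Si](CC)(CC)CC)[C@H]2[C@]3(C)OC(C)(C)O[C@@H]3C=C[C@]2(C)[C@@H]1OCc4ccc(OC)cc4 | intermediate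
37 | C7 allylic alcohol, C7 as in 42 | CC(=O)O[C@H]1C/C(C)=C\[C@H](O)[C@@](O[Si](CC)(CC)CC)([C@]5(C)O[C@@H](C(C)(C)C)OC5=O)[C@@H](O[Si](CC)(CC)CC)[C@H]2[C@]3(C)OC(C)(C)O[C@@H]3C=C[C@]2(C)[C@@H]1OCc4ccc(OC)cc4 | intermediate
38 | γ-lactone, O8 and O9 triethylsilyl ethers | CC(=O)O[C@H]1C/C(C)=C\[C@@H]2OC(=O)[C@@](C)(O)[C@@]2(O[Si](CC)(CC)CC)[C@@H](O[Si](CC)(CC)CC)[C@H]3[C@]4(C)OC(C)(C)O[C@@H]4C=C[C@]3(C)[C@@H]1OCc5ccc(OC)cc5 | intermediate
39 | C8,C9-diol | CC(=O)O[C@H]1C/C(C)=C\[C@@H]2OC(=O)[C@@](C)(O)[C@@]2(O)[C@@H](O)[C@H]3[C@]4(C)OC(C)(C)O[C@@H]4C=C[C@]3(C)[C@@H]1OCc5ccc(OC)cc5 | intermediate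
40 | C3,C9-diacetate | CC(=O)O[C@H]1C/C(C)=C\[C@@H]2OC(=O)[C@@](C)(O)[C@@]2(O)[C@@H](OC(C)=O)[C@H]3[C@]4(C)OC(C)(C)O[C@@H]4C=C[C@]3(C)[C@@H]1OCc5ccc(OC)cc5 | intermediate
41 | C2 alcohol, acetonide in place | CC(=O)O[C@H]1C/C(C)=C\[C@@H]2OC(=O)[C@@](C)(O)[C@@]2(O)[C@@H](OC(C)=O)[C@H]3[C@]4(C)OC(C)(C)O[C@@H]4C=C[C@]3(C)[C@@H]1O | intermediate
42 | CNP0199254.3 | CC(=O)O[C@H]1C/C(C)=C\[C@@H]2OC(=O)[C@@](C)(O)[C@@]2(O)[C@@H](OC(C)=O)[C@H]2[C@](C)(O)[C@H](O)C=C[C@]2(C)[C@@H]1O | target

## Step count and least certain steps

Total step count: 28. Longest linear sequence: 26 (steps 1–3, 5–17 and 19–28; steps 4 and 18 make the side components 7 and 26).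

**Step 22 (proposed new method).**
- What may go wrong: ring closure may lose to oligomerisation or to simple proton transfer. Poor facial selectivity at the aldehyde is also possible, because the open-chain dipolar preference of an aluminium-bound α-alkoxy aldehyde runs against the 2,3-syn product.
- Fallback, known chemistry: set out from 33. Soft enolisation with tBuMe2SiOTf/Et3N in CH2Cl2 at −78 °C should give the tert-butyldimethylsilyl dienol ether F1; the aldehyde C2–H is tertiary and flanked by quaternary C1, so it should stay untouched. MgBr2·OEt2 in CH2Cl2 under high dilution then brings about an intramolecular vinylogous Mukaiyama aldol through the five-membered magnesium chelate between the C3 carbonyl and the PMB ether oxygen. This is the standard way to a 2,3-syn relationship. Hydrolytic work-up returns to the route at 35.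

**Step 19.**
- What may go wrong: insufficient facial selectivity at the ynone (C8 epimer), or proton transfer from C9–H to the enolate in place of addition.
- Fallback: set out from 19. The lithium enolate 27 is added to the aldehyde to give the C8 carbinol F2 (its C8 configuration does not matter), which Dess–Martin oxidation turns into the C8 ketone F3. The bromomagnesium acetylide made from 20 and EtMgBr is then added in CH2Cl2/Et2O, so that magnesium chelates the ketone and the small C9 triethylsilyl ether. The C7 nucleophile then enters from the side that gives the same C8 configuration. Trapping with Et3SiOTf returns to the route at 29.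

**Step 20.**
- What may go wrong: the 1,3-oxygen shift may stall at the congested alkyne, or the cationic gold catalyst may strip silyl ethers first.
- Fallback: set out from 30, isolated after the methanolysis. Semi-hydrogenation (H2, Pd/CaCO3 poisoned with Pb(OAc)2, quinoline) should give the (Z)-allylic tertiary alcohol F4. Oxidative 1,3-transposition with pyridinium chlorochromate, C5H5NH[CrO3Cl] (Babler–Dauben oxidation), moves the oxygen to C7 and returns to the route at 31.

**Step 24.**
- What may go wrong: hydride delivery to the other face of the C7 ketone, because the outer face of the ring conformer is not known in advance.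
- Fallback: set out from 36. The Luche reduction is quenched with AcOH at −78 °C, before acyl transfer, to isolate the 7-epi alcohol F5. Mitsunobu inversion with chloroacetic acid (PPh3, DIAD) gives the C7 chloroacetate F6 of the correct configuration. Thiourea/NaHCO3 in EtOH removes the chloroacetyl group without touching the acetate and gives 37, which closes under DBU and returns to the route at 38.

**Step 13.**
- What may go wrong: loss of chemoselectivity (osmylation of the vinyl group) or of face selectivity on the diene.
- Fallback: set out from 16. Dimethyldioxirane in acetone at −40 °C should epoxidise only the trisubstituted diene terminus, anti to C9, to the vinyl epoxide F7; epoxidation responds far more to alkene substitution than osmylation does. Pd(PPh3)4 under CO2 in THF converts F7 into the cis-cyclic carbonate F8 by ionisation and re-closure at C12, each with inversion. K2CO3 in MeOH then returns to the route at 17.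

## Further compounds

F1 | step 22 | tert-butyldimethylsilyl dienol ether of 33 (enol ether geometry not defined) | O=C[C@@H](OCc1ccc(OC)cc1)[C@@]2(C)C=C[C@H]3OC(C)(C)O[C@@]3(C)[C@@H]2[C@H](O[Si](CC)(CC)CC)[C@@](O[Si](CC)(CC)CC)(C(O[Si](C)(C)C(C)(C)C)=CC(C)=C)[C@]4(C)O[C@@H](C(C)(C)C)OC4=O
F2 | step 19 | C8 carbinol from 19 and 27 (C8 epimers) | C=C[C@@H](OCc1ccc(OC)cc1)[C@@]2(C)C=C[C@H]3OC(C)(C)O[C@@]3(C)[C@@H]2[C@H](O[Si](CC)(CC)CC)C(O)[C@]4(C)O[C@@H](C(C)(C)C)OC4=O
F3 | step 19 | C8 ketone bearing the dioxolanone | C=C[C@@H](OCc1ccc(OC)cc1)[C@@]2(C)C=C[C@H]3OC(C)(C)O[C@@]3(C)[C@@H]2[C@H](O[Si](CC)(CC)CC)C(=O)[C@]4(C)O[C@@H](C(C)(C)C)OC4=O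
F4 | step 20 | (Z)-C6=C7 allylic tertiary alcohol | C=C[C@@H](OCc1ccc(OC)cc1)[C@@]2(C)C=C[C@H]3OC(C)(C)O[C@@]3(C)[C@@H]2[C@H](O[Si](CC)(CC)CC)[C@@](O[Si](CC)(CC)CC)(/C=C\C(C)(C)O)[C@]4(C)O[C@@H](C(C)(C)C)OC4=O
F5 | step 24 | 7-epi allylic alcohol | CC(=O)O[C@H]1C/C(C)=C\[C@@H](O)[C@@](O[Si](CC)(CC)CC)([C@]5(C)O[C@@H](C(C)(C)C)OC5=O)[C@@H](O[Si](CC)(CC)CC)[C@H]2[C@]3(C)OC(C)(C)O[C@@H]3C=C[C@]2(C)[C@@H]1OCc4ccc(OC)cc4
F6 | step 24 | C7 chloroacetate, C7 as in 42 | CC(=O)O[C@H]1C/C(C)=C\[C@H](OC(=O)CCl)[C@@](O[Si](CC)(CC)CC)([C@]5(C)O[C@@H](C(C)(C)C)OC5=O)[C@@H](O[Si](CC)(CC)CC)[C@H]2[C@]3(C)OC(C)(C)O[C@@H]3C=C[C@]2(C)[C@@H]1OCc4ccc(OC)cc4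
F7 | step 13 | C11,C12-epoxide of 16 | C=C[C@@H](OCc1ccc(OC)cc1)[C@@]2(C)C=C[C@H]3O[C@@]3(C)[C@@H]2[C@H](O[Si](CC)(CC)CC)CO[Si](CC)(CC)CC
F8 | step 13 | C11,C12-cis-cyclic carbonate | C=C[C@@H](OCc1ccc(OC)cc1)[C@@]2(C)C=C[C@H]3OC(=O)O[C@@]3(C)[C@@H]2[C@H](O[Si](CC)(CC)CC)CO[Si](CC)(CC)CC
A1 | alternative 1 | 4-(dichloromethyl)-4-methylcyclohexa-2,5-dien-1-one | CC1(C(Cl)Cl)C=CC(=O)C=C1
A2 | alternative 1 | 4-(dichloromethyl)-4,6-dimethyl-5-vinylcyclohex-2-en-1-one | C=C[C@H]1[C@H](C)C(=O)C=C[C@]1(C)C(Cl)Cl
A3 | alternative 2 | fourteen-membered C1,C2-epoxide with (E)-C10=C11, C12 silyl ether | CC(=O)O[C@H]1C/C(C)=C\[C@@H]2OC(=O)[C@@](C)(O)[C@@]2(O)[C@@H](OC(C)=O)/C=C(\C)[C@H](O[Si](C)(C)C(C)(C)C)/C=C\[C@]3(C)O[C@H]13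
A4 | alternative 2 | target as its C12 tert-butyldimethylsilyl ether | CC(=O)O[C@H]1C/C(C)=C\[C@@H]2OC(=O)[C@@](C)(O)[C@@]2(O)[C@@H](OC(C)=O)[C@H]2[C@](C)(O)[C@H](O[Si](C)(C)C(C)(C)C)C=C[C@]2(C)[C@@H]1O
A5 | alternative 3 | (Z)-enal oxime with C10 vinyl group | CC(=O)O[C@@H](C/C(C)=C\C=NO)[C@@H](O[Si](C)(C)C(C)(C)C)[C@@]1(C)C=C[C@H]2OC(C)(C)O[C@@]2(C)[C@@H]1C=C
A6 | alternative 3 | isoxazoline-bridged ten-membered ring | CC(=O)O[C@H]1C/C(C)=C\C2=NO[C@H](C2)[C@H]2[C@]3(C)OC(C)(C)O[C@@H]3C=C[C@]2(C)[C@@H]1O[Si](C)(C)C(C)(C)C
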